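All constants are made up; the rest is arithmetic.

Late in a run the useful question is where free monomer stops, so the examination begins there.

free monomer 0.062 M (fed, over 20 s); initiator 0.12 mM; time 40 min; the fed solution adds 1.0 times the starting volume

    free monomer + initiator → living end + monomer in chains (k1 = 1.2 /M/s)
    free monomer + living end → monomer in chains + living end, rate k2*[living end]*[free monomer] (k2 = 52 /M/s)
    monomer in chains + living end → free monomer + living end, rate k3*[living end] as long as [monomer in chains] is above zero (k3 = 0.30 /s)

- charges are per starting volume, the dose included; the dosed solution carries all of it
- the average divides the monomer in chains by the number of chains begun, living and dead together
- run time (flask): 40 min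

* average number of monomer units in a chain (chains begun, living or dead) at 40 min
* part of the free monomer that has reacted at 40 min

Which charge is smaller? The initiator, 0.12 mM against 0.062 M of free monomer. Each initiator lost makes one living end, and no step removes a living end. So initiator plus living end stays constant. The feed adds one starting volume, and that sum becomes 0.0600 mM.

Where does free monomer stop? Where steps 2 and 3 run equally fast. Then k2 × living end × free monomer equals k3 × living end, and the living end cancels. That leaves the stop level, the free monomer concentration at which the two steps balance, k3/k2 = 5.77 mM. This is the equilibrium monomer concentration.

But step 3 needs monomer in chains. Is there any? After the feed this flask holds 31.0 mM of monomer in total, more than the stop level. So the chains hold the difference.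

Does every chain begin? At the stop level, the half-life of initiator is 1.67 min, shorter than 40 min. So I count every initiator as begun.

Is the time long enough? The excess of free monomer decays with a time constant of 5.34 min, shorter than 40 min. So I read the stop itself: dp 420.5 and conversion 81.4%.

The forecast gives 420.3 and 81.3%. It rests on the same balance, “Propagation and depropagation balance”, but keeps a remainder of 0.015 mM above the stop, where I keep none.

The simulation gives 420 and 81.3%.

In this flask the half-life of free monomer by the step into chains is 3.7 min at 40.0 min, short against 40 min, and the free monomer left is 19% of the charge, where the stop level gives 18.6%. In the neighbouring flask with 0.016 M charged, the same stop level gives 72.1% left and dp 37.2; that flask shows 71.9% left and dp 37.4.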